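## Retrosynthesis (overview)

1. The target has a pyrrole-2-carboxylic acid core with a 5-hydroxyindol-3-yl at C5 and a 2-oxindol-3-yl at C3. I take it that violaceinic acid, as drawn, is the 2-hydroxyindole tautomer of a 3-substituted oxindole.
2. Last disconnections: N-SEM removal and O-debenzylation, which unmask the 5-hydroxyindole.
3. Key disconnection (proposed new method): the C3(pyrrole)–C3'(oxindole) bond. It is formed by carboxylate-directed C3–H alkylation of a 5-(indol-3-yl)pyrrole-2-carboxylic acid with 3-diazooxindole.
4. The C5–indole bond is made earlier by Ir C–H borylation of methyl pyrrole-2-carboxylate followed by Suzuki coupling with a 3-iodoindole.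
5. No rings are formed. Both heterocycles come from commercial materials (pyrrole ester, 5-benzyloxyindole, isatin).

**Assumptions (stated once):**
- The target has no true stereocenter. The drawn 2-hydroxyindole form is achiral, and its oxindole keto tautomer has a C3–H that epimerizes readily. No stereocontrol is needed, and intermediates 11 and 12 are racemic at that carbon.
- Ir borylation of NH methyl pyrrole-2-carboxylate goes to C5 (precedent-based).
- N–H 3-diazooxindole is usable without N-protection.

## Route

**Step 1**
Reactants: 1 methyl 1H-pyrrole-2-carboxylate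
Product: 2 methyl 5-(4,4,5,5-tetramethyl-1,3,2-dioxaborolan-2-yl)-1H-pyrrole-2-carboxylate
Conditions: HBpin (1.5 equiv), [Ir(OMe)(cod)]2 (1.5 mol%), dtbpy (3 mol%), THF, 80 °C
Reagents that add atoms: pinacolborane, B1OC(C)(C)C(C)(C)O1 (supplies the Bpin group)
Why: Sterically controlled Ir C–H borylation occurs at the least hindered α-C–H (C5), distal to the ester. The ester, N–H and ring survive.

**Step 2**
Reactants: 3 5-(benzyloxy)-1H-indole
Product: 4 5-(benzyloxy)-3-iodo-1H-indole
Conditions: I2 (1.05 equiv), KOH (2.2 equiv), DMF, 0 °C → rt, 1 h; use crude immediately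
Reagents that add atoms: iodine, II
Why: Electrophilic iodination at the most nucleophilic indole C3 (base-mediated, known). The benzyl ether is unaffected.

**Step 3**
Reactants: 4
Product: 5 5-(benzyloxy)-3-iodo-1-[(2-trimethylsilylethoxy)methyl]indole
Conditions: NaH (1.2 equiv), then SEMCl (1.2 equiv), DMF, 0 °C, 1 h
Reagents that add atoms: SEM-Cl, C[Si](C)(C)CCOCCl (supplies SEM)
Why: N-alkylation of the indolide. SEM survives the base (Step 5), the Rh(III) conditions (Step 8) and hydrogenolysis.

**Step 4**
Reactants: 2 + 5
Product: 6 methyl 5-[5-(benzyloxy)-1-SEM-indol-3-yl]-1H-pyrrole-2-carboxylate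
Conditions: Pd(dppf)Cl2·CH2Cl2 (5 mol%), K3PO4 (3 equiv), dioxane/H2O 4:1, 80 °C, 6 h
Reagents that add atoms: none
Why: Suzuki–Miyaura coupling. An electron-poor heteroaryl Bpin with an aryl iodide makes the biaryl without needing N-protection on the pyrrole.

**Step 5**
Reactants: 6
Product: 7 5-[5-(benzyloxy)-1-SEM-indol-3-yl]-1H-pyrrole-2-carboxylic acid
Conditions: LiOH·H2O (5 equiv), THF/MeOH/H2O 3:1:1, 60 °C, 6 h; then 1 M citric acid to pH 4
Reagents that add atoms: water/hydroxide, O (the acid OH)
Why: Ester saponification. SEM and the benzyl ether are base-stable. The free acid is the directing group for Step 8.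

**Step 6**
Reactants: 8 isatin
Product: 9 isatin 3-(p-tolylsulfonyl)hydrazone
Conditions: TsNHNH2 (1.1 equiv), MeOH, reflux, 2 h
Reagents that add atoms: p-toluenesulfonyl hydrazide, Cc1ccc(cc1)S(=O)(=O)NN
Why: Condensation at the isatin C3 ketone, which is the more electrophilic carbonyl.

**Step 7**
Reactants: 9
Product: 10 3-diazoindolin-2-one (3-diazooxindole)
Conditions: K2CO3 (2 equiv), MeCN, 40 °C, 2 h, dark; cold filtration, use promptly
Reagents that add atoms: none
Why: Bamford–Stevens-type loss of p-toluenesulfinate from the tosylhydrazone gives the stable acceptor/donor diazo amide.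

**Step 8 (key step)**
Reactants: 7 + 10
Product: 11 3-[5-(5-benzyloxy-1-SEM-indol-3-yl)-2-carboxy-1H-pyrrol-3-yl]indolin-2-one (racemic at oxindole C3)
Conditions: [Cp*RhCl2]2 (4 mol%), AgSbF6 (16 mol%), NaOAc (1.0 equiv), 10 (1.3 equiv), CF3CH2OH, 40 °C, 16 h
Reagents that add atoms: none (diazo 10 is the numbered reactant; N2 is lost)
Why: Carboxylate-directed C–H activation of the acid gives a 5-membered rhodacycle at C3, since C5 is blocked by the indole. Carbene formation from 10, migratory insertion and protodemetalation (AcOH/TFE) give the C3 alkylated pyrrole directly at the oxindole oxidation level.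
Proposed new method: the closest known reaction is Cp*Rh(III)/Ir(III) carboxylate-directed ortho C–H alkylation of benzoic acids with diazo compounds, and Cp*Rh(III) coupling of 3-diazooxindoles with directed arenes. The new features are the substrate (the β C3–H of an NH pyrrole-2-carboxylic acid) and the bond formed (a pyrrole–oxindole C3–C3' bond). The Rh-enolate is protonated, so no stereocenter is controlled and the product epimerizes via its hydroxyindole tautomer.

**Step 9**
Reactants: 11
Product: 12 3-[5-(5-benzyloxy-1H-indol-3-yl)-2-carboxy-1H-pyrrol-3-yl]indolin-2-one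
Conditions: TBAF (1 M in THF, 10 equiv), ethylenediamine (10 equiv), THF, 65 °C, argon, 12 h; acidify to pH 4
Reagents that add atoms: none (N–H formed by protonation)
Why: Fluoride-induced Peterson-type fragmentation of the SEM group (releases CH2O, ethylene, TMSF). The acid, oxindole, pyrrole and benzyl ether are unaffected.

**Step 10**
Reactants: 12
Product: 13 violaceinic acid (target)
Conditions: H2 (1 atm), 10% Pd/C, THF/MeOH 1:1, rt, 4 h, degassed, dark; filter through Celite under argon
Reagents that add atoms: none (hydrogen only)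
Why: Hydrogenolysis of the aryl benzyl ether to the free 5-hydroxyindole. The pyrrole, indole and oxindole are not reduced at 1 atm. Product 13 is the oxindole/2-hydroxyindole tautomeric pair of the target.

## Compound list

| # | Name | SMILES | Role |
|---|---|---|---|
| 1 | methyl 1H-pyrrole-2-carboxylate | COC(=O)c1ccc[nH]1 | starting material |
| 2 | methyl 5-Bpin-pyrrole-2-carboxylate | COC(=O)c1ccc(B2OC(C)(C)C(C)(C)O2)[nH]1 | intermediate |
| 3 | 5-(benzyloxy)-1H-indole | c1ccc(COc2ccc3[nH]ccc3c2)cc1 | starting material |
| 4 | 5-(benzyloxy)-3-iodo-1H-indole | c1ccc(COc2ccc3[nH]cc(I)c3c2)cc1 | intermediate |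
| 5 | 5-(benzyloxy)-3-iodo-1-SEM-indole | c1ccc(COc2ccc3c(c2)c(I)cn3COCC[Si](C)(C)C)cc1 | intermediate |
| 6 | methyl 5-(5-benzyloxy-1-SEM-indol-3-yl)pyrrole-2-carboxylate | COC(=O)c1ccc(-c2cn(COCC[Si](C)(C)C)c3ccc(OCc4ccccc4)cc23)[nH]1 | intermediate |
| 7 | 5-(5-benzyloxy-1-SEM-indol-3-yl)pyrrole-2-carboxylic acid | OC(=O)c1ccc(-c2cn(COCC[Si](C)(C)C)c3ccc(OCc4ccccc4)cc23)[nH]1 | intermediate |
| 8 | isatin | O=C1Nc2ccccc2C1=O | starting material |
| 9 | isatin 3-tosylhydrazone | Cc1ccc(cc1)S(=O)(=O)NN=C1C(=O)Nc2ccccc21 | intermediate |
| 10 | 3-diazoindolin-2-one | [N-]=[N+]=C1C(=O)Nc2ccccc21 | intermediate |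
| 11 | C3-oxindolyl pyrrole acid, SEM/Bn protected (racemic) | OC(=O)c1[nH]c(-c2cn(COCC[Si](C)(C)C)c3ccc(OCc4ccccc4)cc23)cc1C1C(=O)Nc2ccccc21 | intermediate |
| 12 | N-H indole, O-benzyl oxindolyl pyrrole acid (racemic) | OC(=O)c1[nH]c(-c2c[nH]c3ccc(OCc4ccccc4)cc23)cc1C1C(=O)Nc2ccccc21 | intermediate |
| 13 | violaceinic acid (2-hydroxyindole tautomer; oxindole tautomer: …cc1C1C(=O)Nc2ccccc21) | O=C(O)c1[nH]c(-c2c[nH]c3ccc(O)cc23)cc1-c1c(O)[nH]c2ccccc12 | target |

Skeleton check: 13 has a pyrrole with C2-CO2H, C3-oxindolyl, C4-H and C5-(5-hydroxyindol-3-yl), matching the target SMILES. The target has no fixed stereocenters.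

## Totals

- **Total steps:** 10 (Steps 1–10)
- **Longest linear sequence:** 7 steps (3 → 4 → 5 → 6 → 7 → 11 → 12 → 13, numbering steps 2, 3, 4, 5, 8, 9, 10). The pyrrole-ester arm is 6 steps long.

## Three steps most likely to fail

1. **Step 8 (proposed new C3–H alkylation).**
   - Risks: O–H insertion of the diazo compound with the acid, C2–H chemistry at the indole, and poor C3 selectivity.
   - Fallback (known chemistry, different approach): Vilsmeier formylation of oxindole (POCl3/DMF) gives 2-chloroindole-3-carbaldehyde. Henry condensation with MeNO2 and N-protection give the nitrovinyl-indole. Barton–Zard reaction with ethyl isocyanoacetate/DBU gives ethyl 3-(2-chloroindol-3-yl)pyrrole-2-carboxylate. Then Ir C5-borylation, Suzuki coupling with 5, acid hydrolysis of the 2-chloroindole to the oxindole, and the same deprotections.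
2. **Step 1 (C5 versus C4 Ir borylation selectivity).**
   - Fallback: brominate methyl pyrrole-2-carboxylate with NBS, or start from commercial methyl 5-bromopyrrole-2-carboxylate. Couple it with a 1-SEM-5-benzyloxy-3-(tributylstannyl)indole made from 5 by Li–I exchange and Bu3SnCl, in a Stille coupling.
3. **Step 9 (SEM removal on an air-sensitive 3-aryl-oxindole/pyrrole).**
   - Risk: oxidation under the forcing basic conditions.
   - Fallback: use N-Boc indole in place of N-SEM (Step 3). Let the LiOH saponification in Step 5 also remove the Boc group. Run Step 8 on the free-NH indole and finish with hydrogenolysis only, which drops Step 9.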